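**Plan**
- Retrosynthesis: remove the acetate and the C1/C6 oxidation level. Cut C8–C15 together with C15–C16, so that C15 becomes carbon monoxide joining a C8 lactone enolate to a 2-propenyl triflate on C13. Then cut C13–C14 and C8–C14 (C14 = a Mannich CH2), C9–C11, the lactone C7–O and C9–C10, C10–C20 and C5–C6.
- Forward: ring A (from 4,4-dimethylcyclohexadienone) → spiro δ-lactone → ring C (conjugate addition, Mannich methylenation, intramolecular Michael) → ring D (carbonylative closure) → C15 reduction and acetylation → ring A enone and C6 aldehyde.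
- Enabling feature: in ring D (C8–C14–C13–C16–C15), C15 is a carbonyl-level carbon between C8, which is α to the lactone carbonyl C7 and therefore an enolate carbon, and the vinylic C16 of the exocyclic C16=C17 methylene. One CO can thus be stitched between a C8 enolate and a C16 vinyl electrophile; the C15 ketone is an oxidation-level helper, reduced afterwards.
- Stereochemistry: C5 from a catalytic asymmetric conjugate addition; C10 anti to the C5 substituent; C9 by addition directed by the free C1–OH; C13 under thermodynamic control; C8 fixed by the bridging geometry; C15 by hydride attack on the exo face.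

Key step: step 14

Remark: locants C1–C20 are the kaurane numbers of the target; ring A = C1–C5/C10, ring C = C8/C9/C11–C14, ring D = C8/C14/C13/C16/C15.
Assumption: 1 is taken as commercially available (it is otherwise one DDQ dehydrogenation from 4,4-dimethylcyclohex-2-enone).
Assumption: (R)-BINAP is taken to deliver the (5R) adduct 3 by analogy with cyclohex-2-enone; if the sense is opposite, the antipodal ligand is used.
Remark: the C1 carbinol configuration (11–30) and the C8 configuration (13, 18–20, 23–25) are erased later and are drawn as the expected major epimers.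

Step 1
Reactants: 1 4,4-dimethylcyclohexa-2,5-dien-1-one; 2 potassium vinyltrifluoroborate
Product: 3 (5R)-5-ethenyl-4,4-dimethylcyclohex-2-en-1-one
Conditions: [Rh(cod)2]PF6 (cod = 1,5-cyclooctadiene, 3 mol %), (R)-BINAP (3.3 mol %), PhMe/H2O, 100 °C; 1 in excess
Reagents that add atoms: none
Why: Rhodium-catalysed asymmetric conjugate addition (Hayashi–Miyaura type) of the vinyl group to one of the two homotopic enone arms desymmetrises 1, the chiral diphosphine choosing the face and so setting C5, while an excess of 1 suppresses double addition.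

Step 2
Reactants: 3 (5R)-5-ethenyl-4,4-dimethylcyclohex-2-en-1-one; 4 ethyl formate
Product: 5 hydroxymethylene ketone
Conditions: NaH, THF, 0 → 23 °C; then 1 M HCl
Reagents that add atoms: none
Why: Claisen formylation occurs at C10, the only enolisable position (C4 is quaternary, C2 is vinylic), and gives the hydrogen-bonded enol without touching C5.

Step 3
Reactants: 5 hydroxymethylene ketone; 6 2,2,2-trifluoroethyl acrylate
Product: 7 formyl keto ester
Conditions: Et3N (0.2 equiv), CH2Cl2, 23 °C
Reagents that add atoms: none
Why: Amine-catalysed Michael addition of the β-keto aldehyde creates the quaternary C10; the acrylate approaches anti to the neighbouring C5 vinyl group, so C9 ends trans and the formyl carbon C20 cis to that group.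

Step 4
Reactants: 7 formyl keto ester
Product: 9 spirolactone enone, via hydroxy ester 8 (not isolated)
Conditions: NaBH4, EtOH/CH2Cl2, −78 °C; then 23 °C
Reagents that add atoms: none
Why: Chemoselective reduction–lactonisation: the aldehyde is far more electrophilic than the hindered enone carbonyl, and the resulting neopentyl alkoxide closes the δ-lactone on the activated trifluoroethyl ester.

Step 5
Reactants: 9 spirolactone enone
Product: 11 lactone diol, via keto aldehyde 10 (not isolated)
Conditions: O3, CH2Cl2/MeOH, −78 °C; Me2S; then CeCl3·7H2O, NaBH4, −78 → 0 °C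
Reagents that add atoms: ozone, [O-][O+]=O
Why: Ozonolysis cleaves the electron-rich vinyl group in preference to the electron-poor enone C2=C3, and Luche reduction then takes the aldehyde to C6–OH and the enone 1,2 to the allylic alcohol, hydride adding anti to the pseudo-axial C20.

Step 6
Reactants: 11 lactone diol
Product: 12 C6 silyl ether
Conditions: TBSCl, imidazole, CH2Cl2, 0 °C
Reagents that add atoms: tert-butyldimethylsilyl chloride, CC(C)(C)[Si](C)(C)Cl
Why: Selective silylation of the primary C6–OH leaves the hindered secondary allylic C1–OH free to serve as a directing group.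

Step 7
Reactants: 12 C6 silyl ether
Product: 14 unsaturated lactone, via selenide 13 (not isolated)
Conditions: LiN(i-Pr)2 (2.2 equiv), THF, −78 °C; PhSeBr; then H2O2, pyridine, CH2Cl2, 0 → 23 °C
Reagents that add atoms: none
Why: α-Selenenylation of the lactone enolate (C1–OH carried as its lithium alkoxide) and selenoxide syn-elimination can only use a C9–H and therefore give the endocyclic C8=C9 enoate.

Step 8
Reactants: 14 unsaturated lactone; 15 5-bromopent-1-ene
Product: 18 Mannich base, via Grignard reagent 16 (not isolated), via magnesium enolate 17 (not isolated)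
Conditions: 15, Mg, THF, 50 °C; then 14, 16 (3 equiv), CuBr·SMe2 (20 mol %), THF, −40 °C; then [Me2N=CH2]I, −40 → 23 °C; NH4Cl
Reagents that add atoms: N,N-dimethylmethyleneiminium iodide (Eschenmoser's salt), C=[N+](C)C.[I-]
Why: Copper-catalysed conjugate addition of the Grignard reagent to C9 is delivered by the magnesium alkoxide of the equatorial C1–OH, which lies on the C1 face of the enoate, anti to the C5 side chain (this sets C9), and the enolate is trapped in a Mannich reaction trans to the new chain.

Step 9
Reactants: 18 Mannich base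
Product: 19 bis-silyl Mannich base
Conditions: TBSOTf, 2,6-lutidine, CH2Cl2, 0 °C
Reagents that add atoms: tert-butyldimethylsilyl triflate, CC(C)(C)[Si](C)(C)OS(=O)(=O)C(F)(F)F
Why: Silylation of the hindered C1–OH with the silyl triflate protects it before the base-mediated steps, in which a free alkoxide could add to C14 or translactonise.

Step 10
Reactants: 19 bis-silyl Mannich base
Product: 21 α-methylene lactone, via methiodide 20 (not isolated)
Conditions: MeI, MeOH, 23 °C; then DBU, CH2Cl2, 23 °C
Reagents that add atoms: none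
Why: Quaternisation and Hofmann-type (E1cB) elimination of trimethylamine unveil the α-methylene lactone, its methylene carbon C14 being the Mannich carbon.

Step 11
Reactants: 21 α-methylene lactone
Product: 22 methyl ketone
Conditions: PdCl2 (10 mol %), CuCl, O2 (1 atm), DMF/H2O, 23 °C
Reagents that add atoms: water, O
Why: Tsuji–Wacker oxidation converts the terminal monosubstituted alkene Markovnikov-selectively into the methyl ketone, the electron-poor α-methylene lactone and the hindered ring A alkene reacting far more slowly.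

Step 12
Reactants: 22 methyl ketone
Product: 23 tricyclic keto lactone
Conditions: pyrrolidine (0.3 equiv), AcOH (0.3 equiv), MeCN, 40 °C; aqueous work-up
Reagents that add atoms: none
Why: Enamine-mediated intramolecular Michael addition (Stork type, 6-endo-trig at C14) through the internal enamine closes ring C, the only accessible ring size, and reversible enamine/iminium formation lets C13 settle with the acetyl group equatorial and trans to C10.

Step 13
Reactants: 23 tricyclic keto lactone
Product: 25 enol triflate, via potassium enolate 24 (not isolated)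
Conditions: KN(SiMe3)2, THF, −78 °C; PhNTf2, −78 → −40 °C
Reagents that add atoms: N-phenylbis(trifluoromethanesulfonimide), O=S(=O)(N(c1ccccc1)S(=O)(=O)C(F)(F)F)C(F)(F)F
Why: Kinetic deprotonation of the methyl ketone at the methyl carbon C17 and O-sulfonylation give the terminal enol triflate regioselectively, the tertiary C13–H and the hindered lactone C8–H being removed far more slowly at −78 °C so that C13 is not epimerised.

Step 14
Reactants: 25 enol triflate
Product: 27 tetracyclic enone, via lithium enolate 26 (not isolated)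
Conditions: LiN(SiMe3)2, THF, −78 °C; then Pd(PPh3)4 (10 mol %), LiCl, CO (1 atm), −78 → 45 °C
Reagents that add atoms: carbon monoxide, [C-]#[O+]
Why: Proposed new method: LiN(SiMe3)2 forms the lactone enolate at C8 while zerovalent palladium inserts into the vinylic C16–OTf bond; CO insertion gives an acylpalladium whose carbonyl carbon is C15, and intramolecular C-acylation by the C8 enolate (attack on the acylpalladium carbon, then loss of the metal) forms C8–C15 and releases the catalyst. The closest known reactions are the palladium-catalysed carbonylative α-arylation and α-alkenylation of ketone and malonate enolates with aryl or alkenyl (pseudo)halides, and the intramolecular trapping of acylpalladium species by enolates; a lactone enolate that becomes quaternary has not been used in this way. Ring D (C8–C14–C13–C16–C15) closes 5-exo-trig at the acyl carbon and completes the bicyclo[3.2.1]octane. The new quaternary stereocentre C8 is dictated by C13: the acyl group hangs from C13 and can reach only the enolate face on which the two-carbon bridge is cis-1,3-diaxial to C13, so the C8 configuration before enolisation is irrelevant. The step needs C- over O-acylation (O-attack would require a seven-membered enol lactone), carbonylation over direct enolate–vinyl coupling (a four-membered ring) and over base-induced loss of triflate to an alkyne; ring size, the CO atmosphere and addition of the catalyst before warming should secure these.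

Step 15
Reactants: 27 tetracyclic enone
Product: 28 15-alcohol
Conditions: NaBH4, CeCl3·7H2O, MeOH, −78 °C
Reagents that add atoms: none
Why: Luche 1,2-reduction of the enone, with hydride attacking C15 from the exo face (the side of the C14 bridge) away from the C9–C11–C12 bridge and its axial C11–H, should give the endo 15-alcohol required.

Step 16
Reactants: 28 15-alcohol
Product: 29 15-acetate
Conditions: Ac2O, DMAP, pyridine, 23 °C
Reagents that add atoms: acetic anhydride, CC(=O)OC(C)=O
Why: DMAP-catalysed acetylation of the secondary allylic alcohol.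

Step 17
Reactants: 29 15-acetate
Product: 30 diol acetate
Conditions: HF·pyridine, pyridine/THF, 0 → 23 °C
Reagents that add atoms: none
Why: Fluoride cleavage of both silyl ethers under buffered, non-basic conditions should leave the acetate and lactone intact and avoid alkoxide-induced translactonisation onto O1.

Step 18
Reactants: 30 diol acetate
Product: 31 target
Conditions: Dess–Martin periodinane, NaHCO3, CH2Cl2, 0 → 23 °C
Reagents that add atoms: none
Why: Dess–Martin oxidation takes the allylic C1–OH to the ring A enone and the primary C6–OH to the aldehyde under neutral conditions that should not epimerise C5.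

**Compound list**
1 | 4,4-dimethylcyclohexa-2,5-dien-1-one | O=C1C=CC(C)(C)C=C1 | starting material
2 | potassium vinyltrifluoroborate | [K+].C=C[B-](F)(F)F | starting material
3 | (5R)-5-ethenyl-4,4-dimethylcyclohex-2-en-1-one | C=C[C@H]1CC(=O)C=CC1(C)C | intermediate
4 | ethyl formate | CCOC=O | starting material
5 | hydroxymethylene ketone: (5R,6Z)-5-ethenyl-6-(hydroxymethylidene)-4,4-dimethylcyclohex-2-en-1-one | O/C=C1\C(=O)C=CC(C)(C)[C@H]1C=C | intermediate
6 | 2,2,2-trifluoroethyl acrylate | C=CC(=O)OCC(F)(F)F | starting material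
7 | formyl keto ester: 2,2,2-trifluoroethyl 3-[(1S,6R)-6-ethenyl-1-formyl-5,5-dimethyl-2-oxocyclohex-3-en-1-yl]propanoate | O=C[C@@]1(CCC(=O)OCC(F)(F)F)C(=O)C=CC(C)(C)[C@H]1C=C | intermediate
8 | hydroxy ester: 2,2,2-trifluoroethyl 3-[(1S,6R)-6-ethenyl-1-(hydroxymethyl)-5,5-dimethyl-2-oxocyclohex-3-en-1-yl]propanoate | OC[C@@]1(CCC(=O)OCC(F)(F)F)C(=O)C=CC(C)(C)[C@H]1C=C | intermediate
9 | spirolactone enone: (6S,11R)-11-ethenyl-10,10-dimethyl-2-oxaspiro[5.5]undec-8-ene-3,7-dione | O=C1CC[C@]2(CO1)C(=O)C=CC(C)(C)[C@H]2C=C | intermediate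
10 | keto aldehyde: (6S,11R)-10,10-dimethyl-3,7-dioxo-2-oxaspiro[5.5]undec-8-ene-11-carbaldehyde | O=C1CC[C@]2(CO1)C(=O)C=CC(C)(C)[C@H]2C=O | intermediate
11 | lactone diol: (6S,7S,11R)-7-hydroxy-11-(hydroxymethyl)-10,10-dimethyl-2-oxaspiro[5.5]undec-8-en-3-one | O=C1CC[C@]2(CO1)[C@@H](O)C=CC(C)(C)[C@H]2CO | intermediate
12 | C6 silyl ether: (6S,7S,11R)-11-[(tert-butyldimethylsilyloxy)methyl]-7-hydroxy-10,10-dimethyl-2-oxaspiro[5.5]undec-8-en-3-one | O=C1CC[C@]2(CO1)[C@@H](O)C=CC(C)(C)[C@H]2CO[Si](C)(C)C(C)(C)C | intermediate
13 | selenide: 4-(phenylselanyl) derivative of 12 (C8 of the target; mixture of epimers at that carbon) | O=C1C([Se]c3ccccc3)C[C@]2(CO1)[C@@H](O)C=CC(C)(C)[C@H]2CO[Si](C)(C)C(C)(C)C | intermediate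
14 | unsaturated lactone: (6S,7S,11R)-11-[(tert-butyldimethylsilyloxy)methyl]-7-hydroxy-10,10-dimethyl-2-oxaspiro[5.5]undeca-4,8-dien-3-one | O=C1C=C[C@]2(CO1)[C@@H](O)C=CC(C)(C)[C@H]2CO[Si](C)(C)C(C)(C)C | intermediate
15 | 5-bromopent-1-ene | C=CCCCBr | starting material
16 | Grignard reagent: pent-4-en-1-ylmagnesium bromide | C=CCCC[Mg]Br | intermediate
17 | magnesium enolate: bromomagnesium ketene acetal and C1 bromomagnesium alkoxide of the C9 pent-4-enyl adduct of 14 | Br[Mg]OC1=C[C@@H](CCCC=C)[C@]2(CO1)[C@@H](O[Mg]Br)C=CC(C)(C)[C@H]2CO[Si](C)(C)C(C)(C)C | intermediate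
18 | Mannich base: (4S,5R,6S,7S,11R)-11-[(tert-butyldimethylsilyloxy)methyl]-4-[(dimethylamino)methyl]-7-hydroxy-10,10-dimethyl-5-(pent-4-en-1-yl)-2-oxaspiro[5.5]undec-8-en-3-one (side chains at C8 and C9 trans) | O=C1[C@H](CN(C)C)[C@@H](CCCC=C)[C@]2(CO1)[C@@H](O)C=CC(C)(C)[C@H]2CO[Si](C)(C)C(C)(C)C | intermediate
19 | bis-silyl Mannich base: 7-O-tert-butyldimethylsilyl ether of 18 | O=C1[C@H](CN(C)C)[C@@H](CCCC=C)[C@]2(CO1)[C@@H](O[Si](C)(C)C(C)(C)C)C=CC(C)(C)[C@H]2CO[Si](C)(C)C(C)(C)C | intermediate
20 | methiodide: trimethylammonium iodide derived from 19 | O=C1[C@H](C[N+](C)(C)C)[C@@H](CCCC=C)[C@]2(CO1)[C@@H](O[Si](C)(C)C(C)(C)C)C=CC(C)(C)[C@H]2CO[Si](C)(C)C(C)(C)C.[I-] | intermediate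
21 | α-methylene lactone: (5S,6S,7S,11R)-7-(tert-butyldimethylsilyloxy)-11-[(tert-butyldimethylsilyloxy)methyl]-10,10-dimethyl-4-methylidene-5-(pent-4-en-1-yl)-2-oxaspiro[5.5]undec-8-en-3-one | O=C1C(=C)[C@@H](CCCC=C)[C@]2(CO1)[C@@H](O[Si](C)(C)C(C)(C)C)C=CC(C)(C)[C@H]2CO[Si](C)(C)C(C)(C)C | intermediate
22 | methyl ketone: 5-(4-oxopentyl) analogue of 21 with the same configuration | O=C1C(=C)[C@@H](CCCC(C)=O)[C@]2(CO1)[C@@H](O[Si](C)(C)C(C)(C)C)C=CC(C)(C)[C@H]2CO[Si](C)(C)C(C)(C)C | intermediate
23 | tricyclic keto lactone: ring C closed; 13-acetyl equatorial and trans to C10; lactone trans-fused at C8/C9; 1-OTBS; 6-OTBS; C5, C9, C10 and C13 as in 31 | CC(=O)[C@@H]1CC[C@@H]2[C@@H](C1)C(=O)OC[C@]23[C@@H](O[Si](C)(C)C(C)(C)C)C=CC(C)(C)[C@H]3CO[Si](C)(C)C(C)(C)C | intermediate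
24 | potassium enolate: terminal (C16=C17) potassium enolate of 23 | [K+].C=C([O-])[C@@H]1CC[C@@H]2[C@@H](C1)C(=O)OC[C@]23[C@@H](O[Si](C)(C)C(C)(C)C)C=CC(C)(C)[C@H]3CO[Si](C)(C)C(C)(C)C | intermediate
25 | enol triflate: 13-[1-(trifluoromethanesulfonyloxy)ethenyl] analogue of 23 | C=C(OS(=O)(=O)C(F)(F)F)[C@@H]1CC[C@@H]2[C@@H](C1)C(=O)OC[C@]23[C@@H](O[Si](C)(C)C(C)(C)C)C=CC(C)(C)[C@H]3CO[Si](C)(C)C(C)(C)C | intermediate
26 | lithium enolate: C8 lithium lactone enolate of 25 | C=C(OS(=O)(=O)C(F)(F)F)[C@@H]1CC[C@@H]2C(C1)=C(O[Li])OC[C@]23[C@@H](O[Si](C)(C)C(C)(C)C)C=CC(C)(C)[C@H]3CO[Si](C)(C)C(C)(C)C | intermediate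
27 | tetracyclic enone: 1-OTBS, 6-OTBS, 15-oxo-6,7-secokaura-2,16-dien-7,20-olide; C5, C8, C9, C10 and C13 as in 31 | C=C1[C@@H]2CC[C@@H]3[C@](C2)(C(=O)OC[C@]34[C@@H](O[Si](C)(C)C(C)(C)C)C=CC(C)(C)[C@H]4CO[Si](C)(C)C(C)(C)C)C1=O | intermediate
28 | 15-alcohol: endo 15-hydroxy compound from 27, C15 as in 31 | C=C1[C@@H]2CC[C@@H]3[C@](C2)(C(=O)OC[C@]34[C@@H](O[Si](C)(C)C(C)(C)C)C=CC(C)(C)[C@H]4CO[Si](C)(C)C(C)(C)C)[C@@H]1O | intermediate
29 | 15-acetate: acetate of 28 | C=C1[C@@H]2CC[C@@H]3[C@](C2)(C(=O)OC[C@]34[C@@H](O[Si](C)(C)C(C)(C)C)C=CC(C)(C)[C@H]4CO[Si](C)(C)C(C)(C)C)[C@@H]1OC(C)=O | intermediate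
30 | diol acetate: 15-acetoxy-1,6-dihydroxy-6,7-secokaura-2,16-dien-7,20-olide | C=C1[C@@H]2CC[C@@H]3[C@](C2)(C(=O)OC[C@]34[C@@H](O)C=CC(C)(C)[C@H]4CO)[C@@H]1OC(C)=O | intermediate
31 | target: (5R,8S,9S,10S,13R,15R)-15-acetoxy-1,6-dioxo-6,7-secokaura-2,16-dien-7,20-olide | C=C1[C@@H]2CC[C@@H]3[C@](C2)(C(=O)OC[C@]32C(=O)C=CC(C)(C)[C@H]2C=O)[C@@H]1OC(C)=O | target

**Step count and risks**
Total steps: 18. Longest linear sequence: 18 (the route is fully linear from 1).

Steps most likely to fail:

1. Step 14 (Proposed new method). The triflate may be lost through base-induced elimination or triflyl transfer to the enolate, and the enolate may be protonated or O-acylated instead of C-acylated, so that ring D does not close. Fallback with known chemistry, setting out from 25: palladium-catalysed methoxycarbonylation (Pd(OAc)2, dppf, CO, MeOH, Et3N, DMF, 60 °C) gives the methyl acrylate ester F1. Treatment with LiN(SiMe3)2 (THF, −78 °C, cold AcOH quench) then closes ring D by an intramolecular Claisen (Dieckmann-type) acylation of the lactone enolate and rejoins the route at 27.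

2. Step 8. The organocopper reagent may fail to engage the neopentyl-type β-carbon C9 and attack the lactone carbonyl instead; the C1 alkoxide may translactonise; facial control at C9 may be eroded. Fallback setting out from 14: a radical conjugate (Giese) addition of the pent-4-enyl radical (5-iodopent-1-ene, (Me3Si)3SiH, AIBN, PhH, 80 °C), which is less sensitive to the hindered environment and should also add anti to the C5 side chain, gives the C9 pentenyl lactone F2. Deprotonation (LiN(i-Pr)2, 2.2 equiv, −78 °C) and a Mannich reaction with [Me2N=CH2]I then return to 18.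

3. Step 1. Insertion at the β-carbon next to the quaternary C4 may be slow, the second enone arm may also react, and the enantioselectivity may be low. Fallback setting out from 1: a primary-amine-catalysed (9-amino-9-deoxy-epi-quinine or 9-amino-9-deoxy-epi-quinidine, whichever is of the appropriate handedness for (S)-F3; PhCO2H) Michael addition of nitromethane gives the nitromethyl enone F3. A Nef reaction (TiCl3, NH4OAc, aqueous THF) gives the formyl enone F4, and salt-free Wittig methylenation (Ph3P=CH2, THF, −78 °C) returns to 3.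

Further compounds
F1 | step 14 | methyl acrylate ester: 13-[1-(methoxycarbonyl)ethenyl] analogue of 25 | C=C(C(=O)OC)[C@@H]1CC[C@@H]2[C@@H](C1)C(=O)OC[C@]23[C@@H](O[Si](C)(C)C(C)(C)C)C=CC(C)(C)[C@H]3CO[Si](C)(C)C(C)(C)C
F2 | step 8 | C9 pentenyl lactone: 18 lacking the dimethylaminomethyl group | O=C1C[C@@H](CCCC=C)[C@]2(CO1)[C@@H](O)C=CC(C)(C)[C@H]2CO[Si](C)(C)C(C)(C)C
F3 | step 1 | nitromethyl enone: (S)-4,4-dimethyl-5-(nitromethyl)cyclohex-2-en-1-one | O=[N+]([O-])C[C@H]1CC(=O)C=CC1(C)C
F4 | step 1 | formyl enone: (S)-2,2-dimethyl-5-oxocyclohex-3-ene-1-carbaldehyde | O=C[C@H]1CC(=O)C=CC1(C)C
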